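In a one-step world the charge turns into target and stays there; this flask has a further step that eats target, so I watch how long target sits beside free catalyst.

    starting material + reagent + catalyst → catalyst + target (k1 = 6.3 × 10⁶ M⁻² s⁻¹)
    second substrate + reagent + catalyst → catalyst + second product (k2 = 4.5 × 10⁵ M⁻² s⁻¹)
    catalyst + target → catalyst + over-reaction product (k3 = 570 M⁻¹ s⁻¹)
    catalyst + added ligand ⇌ idle complex (K4 = 1800 M⁻¹, k4 = 420 M⁻¹ s⁻¹)

common to all: starting material 2.0 mM; catalyst 2 mol%; added ligand 0.16 mM
- dawn: reagent 1.20 equiv (fed, over 80.0 s); second substrate 1.00 equiv; time 80 s; all but reagent at the start; reagent goes in evenly over 80.0 s, the run ends at 80 s
- noon: reagent 1.20 equiv; second substrate 1.00 equiv (fed, over 80.0 s); time 80 s; a stirred flask in which second substrate is dosed at a steady rate over 80.0 s without added volume, worked up at 80 s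
- summer: reagent 1.20 equiv; second substrate 1.00 equiv; one stirred flow tank at steady state, fed with the mixture as stated, mean residence time 80 s
- autumn: reagent 1.20 equiv; second substrate 1.00 equiv; time 80 s; a closed flask charged with all of it at once and left for 80 s

1. the set-up with the highest amount of target at the outlet or at the end, in percent of the starting material put in ("none" if the first two lie within 2 percentage points) (dawn / noon / summer / autumn / none)
2. amount of target at the outlet or at the end, in percent of the starting material put in, dawn
3. amount of target at the outlet or at the end, in percent of the starting material put in, noon
4. amount of target at the outlet or at the end, in percent of the starting material put in, summer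
5. amount of target at the outlet or at the end, in percent of the starting material put in, autumn

- the stated concentrations are those of everything mixed, before any reaction; amounts are the same in each set-up
- the feed brings no volume worth counting
- run time (dawn): 80 s

**Loss number.** Step 3 takes target in proportion to free catalyst. The ligand exchange relaxes with a half-life of 2.31 s, far shorter than the run, so I hold the free share at 77.6% of the catalyst, reckoned with the ligand as charged. Step 3's constant times free catalyst times run time is my loss number, 1.42; at zero the one-step world returns. Step 2 I set aside: its constant is smaller than step 1's by the selectivity factor 14.0, where the statistical case of equal constants and equal charges gives a factor of 1.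

**Autumn's curve.** In autumn, starting material first falls by 0.470 s⁻¹ of its charge. That rise time of 2.13 s is shorter than the loss time of 56.5 s, so target climbs first. Treating starting material and reagent as equal, making meets loss with 19.4% of the starting material left, near 8.84 s; I expect target to crest there, somewhat below the 80.6% that has reacted by then. Counting the whole charge as made at the start and lost by the loss number, I expect about 24.2% in autumn at the end. Noon has its reagent from the start, so I reckon the same there.

**Slower making.** In dawn, I reckon target as made evenly over the first 66.7 s, as if the reagent went to starting material as it arrives, which gives 46.4%. In summer, the spread of ages keeps one part in one plus the loss number, 41.4% of whatever has reacted. My dawn figure is higher than the summer share and the autumn figure, so I put dawn first.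

**The forecast.** It names dawn: dawn 48% (43% to 53%), noon 26.5% (23% to 30%), summer 33.5% (30% to 37%), autumn 26% (22% to 30%). Its ground: “Feeding the reagent slowly makes the target late”. My dawn figure stands a little lower than its figure.

**The result.** The best set-up is dawn: dawn 45.1%, noon 25.7%, summer 33.4%, autumn 25.2%.

**Reading the end.** In autumn at 80.0 s, target is made at 0.0281 of the rate at which it is used up, and 71.7% stands as over-reaction product. In summer, target is 40.8% of target plus over-reaction product, against my 41.4%. The autumn flask with 0.5 mol% of catalyst has a quarter of the loss number, 0.354, which by the same reckoning keeps 70.2%. That neighbour ends with 68.2% target beside 23.7% over-reaction product.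

The numbers are those of an exercise; no experiment stands behind them.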